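**Retrosynthetic overview**

1. The feruloyl ester C–O bond is disconnected last: the primary alcohol of an (R)-2-(hydroxymethyl)-2-methyl-2H-chromene is acylated with O-acetylferulic acid and the phenol is unmasked at the end.
2. Pyran ring B is the only ring formed. It is made in one operation from a salicylaldehyde that already carries all of ring A (5-acetyl-2-hydroxy-3-methoxybenzaldehyde, from acetovanillone by ortho-formylation) and an (E)-alkenylboronic acid, with catalytic Bn2NH and a chiral phosphoric acid. C4–C3 forms by borono-Mannich alkenyl transfer and O1–C2 by oxa-6π ring closure, which also sets the quaternary stereocentre C2.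
3. Enabling feature (chromene numbering): on ring A the phenolic oxygen O1 (on C8a) and carbon C4 (on C4a) are ortho, so O1–C8a–C4a–C4–C3–C2 of ring B is a masked 1-oxatriene (o-quinone methide) and ring B is its electrocyclization product. The same ortho OH/CHO pair lets the phenol carry the boron reagent to C4.
4. The boronic acid comes from propargyl alcohol by carboalumination–iodination (fixes the E geometry), silylation and iodine–lithium exchange/borylation.

Key step: step 5

Assumption: the sense of induction of the chiral acid in step 5 cannot be predicted with confidence; both enantiomers are commercially available, and the one that gives (2R)-12 would be chosen by trial.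
Remark: 2H-chromenes open photochemically to o-quinone methides, so all material from step 5 onward should be handled with exclusion of UV light and without strong heating.

**Step 1**
Reactants: 1 acetovanillone [1-(4-hydroxy-3-methoxyphenyl)ethanone]
Product: 2 5-acetyl-2-hydroxy-3-methoxybenzaldehyde
Conditions: hexamethylenetetramine (2.5 equiv), TFA, 90 °C; then 2 M aq. HCl, 60 °C
Reagents that add atoms: hexamethylenetetramine, C1N2CN3CN1CN(C2)C3 (formyl carbon); water, O (formyl oxygen)
Why: Duff reaction: the phenol directs the iminium electrophile to its only free ortho position (the para position carries the acetyl group), and hydrolysis of the benzylic iminium gives the aldehyde, as is usual for deactivated phenols such as vanillin.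

**Step 2**
Reactants: 3 propargyl alcohol (prop-2-yn-1-ol)
Product: 5 (E)-3-iodo-2-methylprop-2-en-1-ol, via alkenylalane 4 (not isolated)
Conditions: AlMe3 (3 equiv), Cp2ZrCl2 (0.25 equiv), CH2Cl2, 0 °C to rt; then I2, THF, −30 to 0 °C; aqueous work-up
Reagents that add atoms: trimethylaluminium, C[Al](C)C (methyl group); iodine, II (iodine atom)
Why: Negishi zirconium-catalysed carboalumination adds Me–Al syn across the alkyne with aluminium at the terminal carbon, and iodinolysis of the C–Al bond with retention fixes the E geometry (I cis to CH3).

**Step 3**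
Reactants: 5 (E)-3-iodo-2-methylprop-2-en-1-ol
Product: 6 tert-butyl{[(E)-3-iodo-2-methylprop-2-en-1-yl]oxy}diphenylsilane
Conditions: TBDPSCl, imidazole, CH2Cl2, 0 °C to rt
Reagents that add atoms: tert-butyl(chloro)diphenylsilane, CC(C)(C)[Si](Cl)(c1ccccc1)c1ccccc1
Why: Standard silyl ether formation on a primary allylic alcohol; the bulky, acid-stable TBDPS group should survive steps 4 and 5 and makes the two future C2 substituents (CH3 and CH2OSi) sterically distinct.

**Step 4**
Reactants: 6 tert-butyl{[(E)-3-iodo-2-methylprop-2-en-1-yl]oxy}diphenylsilane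
Product: 9 [(E)-3-{[tert-butyl(diphenyl)silyl]oxy}-2-methylprop-1-en-1-yl]boronic acid, via alkenyllithium 7 (not isolated), via lithium alkenyl(triisopropoxy)borate 8 (not isolated)
Conditions: t-BuLi (2.1 equiv), Et2O, −78 °C; B(OiPr)3, −78 °C to rt; 1 M aq. HCl, 0 °C, brief
Reagents that add atoms: triisopropyl borate, CC(C)OB(OC(C)C)OC(C)C (boron); water, O (oxygens of B(OH)2)
Why: Iodine–lithium exchange proceeds with retention of alkene geometry, the alkenyllithium is trapped by the borate, and hydrolysis of the ate complex gives the boronic acid (standard halogen–metal exchange/borylation).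

**Step 5**
Reactants: 2 5-acetyl-2-hydroxy-3-methoxybenzaldehyde; 9 [(E)-3-{[tert-butyl(diphenyl)silyl]oxy}-2-methylprop-1-en-1-yl]boronic acid
Product: 12 1-[(2R)-2-({[tert-butyl(diphenyl)silyl]oxy}methyl)-8-methoxy-2-methyl-2H-chromen-6-yl]ethanone, via Petasis adduct 10 (not isolated), via o-quinone methide 11 (not isolated)
Conditions: Bn2NH (20 mol%), TRIP [3,3'-bis(2,4,6-triisopropylphenyl)-1,1'-binaphthyl-2,2'-diyl hydrogen phosphate] (20 mol%, using the enantiomer that gives the 2R product), 9 (1.3 equiv), toluene, rt then 50 °C, exclusion of light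
Reagents that add atoms: none
Why: Proposed new method: a Petasis–Finn borono-Mannich/oxa-6π cascade run under asymmetric counteranion-directed catalysis, in which Bn2NH condenses with the aldehyde of 2, the phenol binds 9 as a tetracoordinate boronate that delivers the alkenyl group with retention to the neighbouring iminium carbon (C4–C3 bond, adduct 10), and the TRIP anion, hydrogen-bonded to the phenol OH, assists loss of the protonated amine to give the (Z)-o-quinone methide 11 still bound to the chiral acid. Ring B should then close by thermal disrotatory oxa-6π electrocyclization of the 1-oxatriene O1–C8a–C4a–C4–C3–C2 (formally a 6-endo-trig attack of O1 on C2), forming O1–C2 and releasing amine and acid for the next turnover. The closest known reactions are the racemic amine-catalysed Petasis–Finn synthesis of 2H-chromenes from salicylaldehydes and alkenylboronic acids, and the cyclization of 2-hydroxyaryl allylic alcohols to 2,2-disubstituted 2H-chromenes through a chiral contact ion pair with a BINOL N-triflylphosphoramide; merging the two has not been shown. The C2 stereocentre should be set by the chiral phosphate, which selects one helical sense of the cyclizing oxatriene; together with the fixed E geometry of the C2=C3 bond inherited from 9 this defines which face of C2 is attacked, and the size difference between CH3 and CH2OTBDPS should sharpen the choice. The step needs two selectivities: aldehyde over acetyl ketone, secured because only the carbonyl ortho to the phenol can receive the alkenyl group from the phenol-bound boronate; and ring closure inside the ion pair faster than escape of free 11, favoured by the non-polar solvent and moderate temperature.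

**Step 6**
Reactants: 12 1-[(2R)-2-({[tert-butyl(diphenyl)silyl]oxy}methyl)-8-methoxy-2-methyl-2H-chromen-6-yl]ethanone
Product: 13 1-[(2R)-2-(hydroxymethyl)-8-methoxy-2-methyl-2H-chromen-6-yl]ethanone
Conditions: TBAF, AcOH (1:1), THF, rt
Reagents that add atoms: none
Why: Fluoride-mediated desilylation driven by Si–F bond formation; acetic acid buffering keeps the medium non-basic for the enolizable aryl ketone, and the stereocentre is not involved.

**Step 7**
Reactants: 13 1-[(2R)-2-(hydroxymethyl)-8-methoxy-2-methyl-2H-chromen-6-yl]ethanone; 14 (E)-4-acetoxy-3-methoxycinnamic acid (O-acetylferulic acid)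
Product: 15 [(2R)-6-acetyl-8-methoxy-2-methyl-2H-chromen-2-yl]methyl (2E)-3-(4-acetoxy-3-methoxyphenyl)prop-2-enoate
Conditions: EDC·HCl, DMAP (10 mol%), CH2Cl2, 0 °C to rt
Reagents that add atoms: none
Why: Steglich esterification passes the carbodiimide-activated acid through the acyl-DMAP cation to the neopentyl-type primary alcohol (acylation at oxygen, so the hindered carbon is not attacked), while the acetate mask prevents self-acylation of the ferulic phenol.

**Step 8**
Reactants: 15 [(2R)-6-acetyl-8-methoxy-2-methyl-2H-chromen-2-yl]methyl (2E)-3-(4-acetoxy-3-methoxyphenyl)prop-2-enoate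
Product: 16 [(2R)-6-acetyl-8-methoxy-2-methyl-2H-chromen-2-yl]methyl (2E)-3-(4-hydroxy-3-methoxyphenyl)prop-2-enoate (CNP0168033.1)
Conditions: pyrrolidine (2 equiv), CH2Cl2, 0 °C to rt
Reagents that add atoms: none
Why: Chemoselective aminolysis: the phenolic acetate is an activated aryl ester and should be cleaved much faster than the alkyl cinnamate ester, leaving ketone, chromene and stereocentre untouched.

**Compound list**

1 | acetovanillone, 1-(4-hydroxy-3-methoxyphenyl)ethanone | CC(=O)c1ccc(O)c(OC)c1 | starting material
2 | 5-acetyl-2-hydroxy-3-methoxybenzaldehyde | CC(=O)c1cc(OC)c(O)c(C=O)c1 | intermediate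
3 | propargyl alcohol (prop-2-yn-1-ol) | C#CCO | starting material
4 | (E)-alkenylalane, dimethylaluminium alkoxide of (E)-3-(dimethylalumanyl)-2-methylprop-2-en-1-ol | C[Al](C)OC/C(C)=C/[Al](C)C | intermediate (not isolated)
5 | (E)-3-iodo-2-methylprop-2-en-1-ol | OC/C(C)=C/I | intermediate
6 | tert-butyl{[(E)-3-iodo-2-methylprop-2-en-1-yl]oxy}diphenylsilane | CC(C)(C)[Si](c1ccccc1)(c1ccccc1)OC/C(C)=C/I | intermediate
7 | (E)-alkenyllithium from 6 (Li in place of I) | [Li]/C=C(\C)CO[Si](c1ccccc1)(c1ccccc1)C(C)(C)C | intermediate (not isolated)
8 | lithium [(E)-alkenyl]triisopropoxyborate | [Li+].CC(C)O[B-](OC(C)C)(OC(C)C)/C=C(\C)CO[Si](c1ccccc1)(c1ccccc1)C(C)(C)C | intermediate (not isolated)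
9 | [(E)-3-{[tert-butyl(diphenyl)silyl]oxy}-2-methylprop-1-en-1-yl]boronic acid | CC(C)(C)[Si](c1ccccc1)(c1ccccc1)OC/C(C)=C/B(O)O | intermediate
10 | Petasis adduct, 1-{3-[(E)-1-(dibenzylamino)-4-{[tert-butyl(diphenyl)silyl]oxy}-3-methylbut-2-en-1-yl]-4-hydroxy-5-methoxyphenyl}ethanone (benzylic configuration not defined, lost in the next event) | CC(=O)c1cc(OC)c(O)c(c1)C(N(Cc1ccccc1)Cc1ccccc1)/C=C(\C)CO[Si](c1ccccc1)(c1ccccc1)C(C)(C)C | intermediate (not isolated)
11 | o-quinone methide, 4-acetyl-2-methoxy-6-[(E)-4-{[tert-butyl(diphenyl)silyl]oxy}-3-methylbut-2-en-1-ylidene]cyclohexa-2,4-dien-1-one, exocyclic C=C with the alkenyl chain cis to the carbonyl (Z) | O=C1C(OC)=CC(C(C)=O)=C/C1=C/C=C(\C)CO[Si](c2ccccc2)(c2ccccc2)C(C)(C)C | intermediate (not isolated)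
12 | 1-[(2R)-2-({[tert-butyl(diphenyl)silyl]oxy}methyl)-8-methoxy-2-methyl-2H-chromen-6-yl]ethanone | CC(C)(C)[Si](c1ccccc1)(c1ccccc1)OC[C@@]2(C)C=Cc3cc(C(C)=O)cc(OC)c3O2 | intermediate
13 | 1-[(2R)-2-(hydroxymethyl)-8-methoxy-2-methyl-2H-chromen-6-yl]ethanone | OC[C@@]1(C)C=Cc2cc(C(C)=O)cc(OC)c2O1 | intermediate
14 | (E)-4-acetoxy-3-methoxycinnamic acid (O-acetylferulic acid) | CC(=O)Oc1ccc(/C=C/C(=O)O)cc1OC | starting material
15 | [(2R)-6-acetyl-8-methoxy-2-methyl-2H-chromen-2-yl]methyl (2E)-3-(4-acetoxy-3-methoxyphenyl)prop-2-enoate | CC(=O)Oc1ccc(/C=C/C(=O)OC[C@@]2(C)C=Cc3cc(C(C)=O)cc(OC)c3O2)cc1OC | intermediate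
16 | [(2R)-6-acetyl-8-methoxy-2-methyl-2H-chromen-2-yl]methyl (2E)-3-(4-hydroxy-3-methoxyphenyl)prop-2-enoate | COc1cc(/C=C/C(=O)OC[C@@]2(C)C=Cc3cc(C(C)=O)cc(OC)c3O2)ccc1O | target

**Step count and risks**

Total step count: 8. Longest linear sequence: 7 steps (steps 2, 3, 4, 5, 6, 7, 8 from propargyl alcohol).

Steps most likely to fail:

1. Step 5 (proposed new method). The o-quinone methide may leave the chiral ion pair and close without control, or the acid may reopen and reclose the product, so that enantioface selection is poor or erodes. Alkenyl transfer from a trisubstituted alkenylboronic acid may also be slow. Fallback, setting out from 2 and 9: the established racemic Petasis–Finn condensation (Bn2NH 20–40 mol%, no chiral acid, dioxane, 90 °C) should give the racemic silyl ether F1. Preparative chromatography on a polysaccharide-based chiral stationary phase (supercritical CO2/alcohol) should then separate the (R)-enantiomer, which is 12 and rejoins the route there, from the (S)-enantiomer F2, which is set aside. The stereocentre is then obtained by resolution instead of catalyst control.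

2. Step 4. Protodeboronation, partial dehydration to the boroxine and losses on isolation may give a boronic acid of uncertain purity and stoichiometry. Fallback, setting out from 6: Miyaura borylation (B2pin2, PdCl2(PPh3)2, PPh3, KOPh, toluene, 50 °C) should give, with retention of geometry, the pinacol boronate F3. KHF2 in aqueous MeOH should convert it into the crystalline potassium trifluoroborate F4, which is purified by recrystallization and hydrolysed (silica gel, water, rt) just before use. The route is rejoined at 9.

3. Step 8. The amine may over-react by aminolysis of the cinnamate ester or conjugate addition to it instead of cleaving only the aryl acetate. Fallback, setting out from 13: heating with Meldrum's acid (toluene, 85 °C) should give the malonic half ester F5. Knoevenagel–Doebner condensation of F5 with vanillin (pyridine, catalytic piperidine, rt to 40 °C) should then give the E-configured ferulate directly with loss of CO2, so that no phenol protecting group is needed and 15 is bypassed. The route is rejoined at 16.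

**Further compounds**

F1 | step 5 | racemic 1-[2-({[tert-butyl(diphenyl)silyl]oxy}methyl)-8-methoxy-2-methyl-2H-chromen-6-yl]ethanone | CC(C)(C)[Si](c1ccccc1)(c1ccccc1)OCC2(C)C=Cc3cc(C(C)=O)cc(OC)c3O2
F2 | step 5 | 1-[(2S)-2-({[tert-butyl(diphenyl)silyl]oxy}methyl)-8-methoxy-2-methyl-2H-chromen-6-yl]ethanone | CC(C)(C)[Si](c1ccccc1)(c1ccccc1)OC[C@]2(C)C=Cc3cc(C(C)=O)cc(OC)c3O2
F3 | step 4 | tert-butyl{[(E)-2-methyl-3-(4,4,5,5-tetramethyl-1,3,2-dioxaborolan-2-yl)prop-2-en-1-yl]oxy}diphenylsilane | CC(C)(C)[Si](c1ccccc1)(c1ccccc1)OC/C(C)=C/B1OC(C)(C)C(C)(C)O1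
F4 | step 4 | potassium [(E)-3-{[tert-butyl(diphenyl)silyl]oxy}-2-methylprop-1-en-1-yl]trifluoroborate | [K+].CC(C)(C)[Si](c1ccccc1)(c1ccccc1)OC/C(C)=C/[B-](F)(F)F
F5 | step 8 | 3-{[(2R)-6-acetyl-8-methoxy-2-methyl-2H-chromen-2-yl]methoxy}-3-oxopropanoic acid | OC(=O)CC(=O)OC[C@@]1(C)C=Cc2cc(C(C)=O)cc(OC)c2O1
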